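One unit of target takes one unit of first nucleophile and one unit of other capture product takes one unit of second nucleophile, so the readings tell us what is left of each nucleophile.

| setting | ash | maple | birch | spring | autumn | midnight | noon | dawn |
|---|---|---|---|---|---|---|---|---|
| starting material | 0.20 M | 0.20 M | 0.20 M | 0.20 M | 0.20 M | 0.20 M | 0.20 M | 0.20 M |
| first nucleophile | 0.18 M | 0.18 M | 0.18 M | 0.180 M | 0.180 M (fed, over 6.0 min) | 0.180 M (fed, over 6.0 min) | 0.180 M | 0.180 M (fed, over 1.5 min) |
| second nucleophile | 0.10 M | 0.050 M | 0.20 M | 0.100 M | 0.100 M | 0.100 M | 0.100 M | 0.100 M |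
| capture agent | 0.010 M | 0.010 M | 0.010 M | 0.0100 M | 0.0100 M | 0.0100 M | 0.0100 M | 0.0100 M |
| temperature | 55 °C | 70 °C | 55 °C |  |  | 70 °C | 70 °C | 70 °C |
| remark | run made earlier | run made earlier | run made earlier | everything together at the start at 40 °C, warmed to 70 °C at 6.0 min | the addition at 40 °C, then warmed to 70 °C; the feed brings no volume worth counting | all else is in the flask from the start; the feed brings no volume worth counting | everything together at the start | all else is in the flask from the start; the feed brings no volume worth counting |
| time |  |  |  | 8.0 min | 8.0 min | 8.0 min | 8.0 min | 8.0 min |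

| run | time / min | target / % | other capture product / % | starting material / % |
|---|---|---|---|---|
| ash | 0.667 | 3.4 | 0 | 97.1 |
| ash | 2.00 | 8.1 | 1.7 | 90.6 |
| ash | 3.00 | 11.7 | 1.6 | 83.7 |
| ash | 5.00 | 17.4 | 3.9 | 73.8 |
| ash | 8.00 | 24.9 | 6.3 | 63.6 |
| ash | 10.0 | 30.1 | 7.4 | 58.5 |
| maple | 0.667 | 11.5 | 0 | 83.4 |
| maple | 2.00 | 26.7 | 4.1 | 55.2 |
| maple | 3.00 | 36.1 | 7.9 | 41.3 |
| maple | 5.00 | 45.1 | 8.8 | 21.7 |
| maple | 8.00 | 53.2 | 11.8 | 9.5 |
| maple | 10.0 | 54.0 | 11.2 | 5.7 |
| birch | 3.00 | 7.9 | 5.4 | 82.7 |
| birch | 6.00 | 17.1 | 8.1 | 72.7 |
| birch | 10.0 | 25.4 | 13.0 | 56.7 |
| birch | 12.0 | 30.0 | 16.4 | 51.4 |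
| birch | 15.0 | 31.2 | 17.7 | 42.4 |
| birch | 20.0 | 37.7 | 22.2 | 32.6 |

(scatter of a reading: 1 percentage point)



1. the best flask by share of target in target plus other capture product; "all alike" if 1.5 percentage points covers them all (spring / autumn / midnight / noon / dawn / all alike)
2. share of target in target plus other capture product at the end, spring
3. share of target in target plus other capture product at the end, autumn
4. share of target in target plus other capture product at the end, midnight
5. share of target in target plus other capture product at the end, noon
6. share of target in target plus other capture product at the end, dawn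

What ratio do the nucleophiles keep? In maple at 10.0 min, the fractions left are 40.0% of first and 55.2% of second nucleophile. We work with these fractions left, and their logarithms give 1.54. This ratio, ln(fraction of first left) over ln(fraction of second left), is s, the selectivity factor, a reading that stays constant if both nucleophiles compete for one intermediate at one temperature. The maple reading at 5.00 min gives 1.60. At 55 °C, ash gives 2.54 and birch 2.16, so the colder runs read higher.

What share does s give? At any moment the target's share is s[first]/(s[first]+[second]), which at the charges and 70 °C is 73.5% at the start. With s above one, first nucleophile falls faster as a fraction, so we expect noon to slip below that start share.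

When does the first nucleophile arrive? In midnight, by 2.00 min a third of the feed is in, while maple has lost about half of its starting material. Putting that third of the feed against the whole charge of second nucleophile, the formula gives 48.1%. That is a rough figure and no limit: it leaves out what capture has used of each nucleophile by then. Spring and autumn have 2.00 min warm, so we expect shallow conversion and a high share in both. We therefore put spring and autumn first, then noon, dawn and midnight.

The forecast chose spring, with spring 73%, autumn 71%, midnight 50%, noon 70% and dawn 64%, holding that “Slow feed starves first nucleophile early”.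

The flasks give spring, with spring 73.6%, autumn 72.0%, midnight 51.8%, noon 71.0% and dawn 66.3%.

    starting material → open intermediate (k = 0.00490 /s, Ea = 102 kJ/mol)
    first nucleophile + open intermediate → target (k = 2.90 /M/s, Ea = 41.0 kJ/mol)
    second nucleophile + open intermediate → other capture product (k = 1.90 /M/s, Ea = 66.0 kJ/mol)
    open intermediate → solvolysis product (k = 0.170 /s, Ea = 92.0 kJ/mol)
    open intermediate + capture agent → trapped intermediate (k = 0.680 /M/s, Ea = 38.0 kJ/mol)
    2 starting material → homo dimer (k = 6.20 × 10⁻⁵ /M/s, Ea = 64.0 kJ/mol)
    (constants at 70 °C)

In noon at 8.00 min, 47% of first and 61% of second nucleophile are left, which gives s = 1.53 against the 1.54 read from maple. Spring read at 30 min has 57.2% of its second nucleophile left. Raising that fraction to the power s puts first nucleophile at 42.3%, and the flask holds 41.5%. Those fractions give a share of 70.8%, and the flask gives 71.1%.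

The data come from a simulation for an exercise; the scatter is artificial.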